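**Plan**

1. Quinone numbering: C1(=O), C2(OH), C3(C21H43), C4(=O), C5(OMe), C6(H); C1' is the first chain carbon. Retrosynthetic cuts, in order: the C2 hydroxyl back to a tert-butyl ether; then C4–C5 and C6–H, with the transannular C1–C4 bond restored, which contracts the six-membered quinone ring to a four-membered cyclobutenone ring; then C1–C6 (carbinol–alkyne); then C3–C1' (ring–chain).
2. Forward: the C21 chain is joined to the squarate four-membered ring, methoxyacetylide is added to the carbonyl that becomes C1, the four-membered ring C1–C2–C3–C4 is expanded by the two alkyne carbons C6 and C5 to the quinone ring, and the tert-butyl group is removed last.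
3. Enabling feature: C1, C2, C3 and C4 are four contiguous ring carbons carrying O, O, C, O, which is the squaric acid pattern. The remaining C5(OMe)=C6(H) unit is a methoxyalkyne, and the C6 hydrogen is the former carbinol hydrogen. Breaking C1–C4 and bonding C4 to C5 therefore gives this quinone with all four substituents placed by connectivity.
4. Stereochemistry: the target has no stereocentre and no stereogenic double bond; the single racemic carbinol centre made in step 3 becomes the C1 carbonyl in step 4.

Key step: step 4

Remark on the chemistry: the target is made and drawn as the 2-hydroxy-1,4-benzoquinone tautomer of the given SMILES; it is achiral.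

**Route**

Step 1
Reactants: 1 1-heneicosanol
Product: 2 1-iodoheneicosane
Conditions: PPh3, I2, imidazole, THF, 0 °C → rt
Reagents that add atoms: iodine, II
Why: Appel-type iodination of an unhindered primary alcohol, in which the alkoxyphosphonium ion is displaced by iodide in an SN2 step; no stereocentre is involved.

Step 2
Reactants: 2 1-iodoheneicosane; 3 di-tert-butyl squarate (3,4-di-tert-butoxycyclobut-3-ene-1,2-dione)
Product: 7 3-tert-butoxy-4-heneicosylcyclobut-3-ene-1,2-dione, via heneicosyllithium 4 (not isolated), via lithium alkoxide adduct 5 (not isolated), via adduct trifluoroacetate 6 (not isolated)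
Conditions: t-BuLi (2.1 equiv), Et2O/pentane, −78 → 0 °C; then 3, THF, −78 °C; then (CF3CO)2O, −78 °C; aq NaHCO3
Reagents that add atoms: none
Why: Lithium–iodine exchange gives the primary alkyllithium, which adds 1,2 to one carbonyl of the squarate ester; O-trifluoroacetylation of the adduct then triggers the acid-type 1,2-carbonyl transposition (ionisation assisted by the enol ether oxygen, loss of one tert-butyl group) that is standard for squarate adducts and leaves no stereocentre.

Step 3
Reactants: 7 3-tert-butoxy-4-heneicosylcyclobut-3-ene-1,2-dione; 8 chloroacetaldehyde dimethyl acetal (2-chloro-1,1-dimethoxyethane)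
Product: 11 3-tert-butoxy-2-heneicosyl-4-hydroxy-4-(methoxyethynyl)cyclobut-2-en-1-one (racemic), via lithium methoxyacetylide 9 (not isolated), via lithium alkoxide 10 (not isolated)
Conditions: 8, LiNEt2 (3.0 equiv, from n-BuLi and Et2NH), THF, 0 °C; then 7, −78 °C; cold H2O/pH 7 phosphate buffer; crude 11 used without silica gel
Reagents that add atoms: none
Why: Twofold elimination (methanol, then HCl) from the chloroacetal with lithium diethylamide gives lithium methoxyacetylide, which undergoes regioselective 1,2-addition to the ketone-type carbonyl next to the tert-butoxy-bearing carbon and not to the vinylogous-ester carbonyl next to the alkyl-bearing carbon; the new carbinol centre is racemic and is destroyed in step 4.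

Step 4
Reactants: 11 3-tert-butoxy-2-heneicosyl-4-hydroxy-4-(methoxyethynyl)cyclobut-2-en-1-one
Product: 14 2-tert-butoxy-3-heneicosyl-5-methoxy-1,4-benzoquinone, via enynylketene 12 (not isolated), via aryl diradical 13 (not isolated)
Conditions: toluene (degassed, dilute), 110 °C
Reagents that add atoms: none
Why: Heating opens the C1–C4 bond of the cyclobutenone in a conrotatory 4π-electrocyclic step to the enynylketene 12, whose ketene carbon (C4) bonds to the methoxy-bearing alkyne carbon (C5) to give the six-membered diradical 13 (σ-radical at C6, phenoxyl-type π-radical on the C4 oxygen), and transfer of the hydroxyl hydrogen from the C1 oxygen to C6 then gives the quinone. The closest known reaction type is the Moore rearrangement of 4-alkynyl-4-hydroxycyclobutenones to 1,4-benzoquinones, which is established for 3-alkoxy-2-alkyl cyclobutenones of this substitution pattern. The only ring closed is the six-membered quinone ring, by a 6-endo-dig diradical closure of the ketene onto the alkyne (a relative of the Myers–Saito cycloaromatisation), so that the four-membered ring is expanded by two atoms. No stereocentre is formed, and the racemic carbinol centre becomes the C1 carbonyl carbon. The step needs (a) the alkyne cis to the ketene, which outward rotation of the donor hydroxyl group during ring opening should secure, (b) 6-endo over 5-exo closure (the latter would lead to a 2-alkylidenecyclopent-4-ene-1,3-dione), expected because a methoxy group, unlike an aryl, silyl or ester group, does not stabilise the exocyclic vinyl radical of the five-ring pathway, and (c) the substituent pattern, which is fixed by connectivity because C5 can only bond to the ketene carbon next to the alkyl-bearing C3.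

Step 5
Reactants: 14 2-tert-butoxy-3-heneicosyl-5-methoxy-1,4-benzoquinone
Product: 15 3-heneicosyl-2-hydroxy-5-methoxy-1,4-benzoquinone (target)
Conditions: CF3CO2H, CH2Cl2, 0 °C → rt
Reagents that add atoms: none
Why: Acidolysis of the tert-butyl vinylogous ester (E1 loss of the tert-butyl cation as isobutene) frees the C2 hydroxyl, while the methyl vinylogous ester at C5 cannot ionise in this way and should stay intact under anhydrous acid.

**Compound list**

1 | 1-heneicosanol | CCCCCCCCCCCCCCCCCCCCCO | starting material
2 | 1-iodoheneicosane | CCCCCCCCCCCCCCCCCCCCCI | intermediate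
3 | di-tert-butyl squarate (3,4-di-tert-butoxycyclobut-3-ene-1,2-dione) | CC(C)(C)OC1=C(OC(C)(C)C)C(=O)C1=O | starting material
4 | heneicosyllithium | [Li]CCCCCCCCCCCCCCCCCCCCC | intermediate (not isolated)
5 | lithium 2,3-di-tert-butoxy-1-heneicosyl-4-oxocyclobut-2-en-1-olate | CCCCCCCCCCCCCCCCCCCCCC1(O[Li])C(=O)C(OC(C)(C)C)=C1OC(C)(C)C | intermediate (not isolated)
6 | 2,3-di-tert-butoxy-1-heneicosyl-4-oxocyclobut-2-en-1-yl trifluoroacetate | CCCCCCCCCCCCCCCCCCCCCC1(OC(=O)C(F)(F)F)C(=O)C(OC(C)(C)C)=C1OC(C)(C)C | intermediate (not isolated)
7 | 3-tert-butoxy-4-heneicosylcyclobut-3-ene-1,2-dione | CCCCCCCCCCCCCCCCCCCCCC1=C(OC(C)(C)C)C(=O)C1=O | intermediate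
8 | chloroacetaldehyde dimethyl acetal (2-chloro-1,1-dimethoxyethane) | COC(CCl)OC | starting material
9 | lithium methoxyacetylide | [Li]C#COC | intermediate (not isolated)
10 | lithium 2-tert-butoxy-3-heneicosyl-1-(methoxyethynyl)-4-oxocyclobut-2-en-1-olate | CCCCCCCCCCCCCCCCCCCCCC1=C(OC(C)(C)C)C(O[Li])(C#COC)C1=O | intermediate (not isolated)
11 | 3-tert-butoxy-2-heneicosyl-4-hydroxy-4-(methoxyethynyl)cyclobut-2-en-1-one (racemic) | CCCCCCCCCCCCCCCCCCCCCC1=C(OC(C)(C)C)C(O)(C#COC)C1=O | intermediate
12 | (3Z)-3-tert-butoxy-2-heneicosyl-4-hydroxy-6-methoxyhexa-1,3-dien-5-yn-1-one (enynylketene) | CCCCCCCCCCCCCCCCCCCCCC(=C=O)/C(OC(C)(C)C)=C(O)\C#COC | intermediate (not isolated)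
13 | 3-tert-butoxy-2-heneicosyl-4-hydroxy-6-methoxyphenoxyl-5-yl diradical | CCCCCCCCCCCCCCCCCCCCCC1=C(OC(C)(C)C)C(O)=[C]C(OC)=C1[O] | intermediate (not isolated)
14 | 2-tert-butoxy-3-heneicosyl-5-methoxy-1,4-benzoquinone | CCCCCCCCCCCCCCCCCCCCCC1=C(OC(C)(C)C)C(=O)C=C(OC)C1=O | intermediate
15 | 3-heneicosyl-2-hydroxy-5-methoxy-1,4-benzoquinone | CCCCCCCCCCCCCCCCCCCCCC1=C(O)C(=O)C=C(OC)C1=O | target

**Step count and risks**

Total step count: 5. Longest linear sequence: 5 steps (1 → 2 → 7 → 11 → 14 → 15); compounds 3 and 8 are used as purchased.

The three steps most likely to fail: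

Step 4 (key step). The enynylketene may partition into the 5-exo closure and give an alkylidenecyclopentenedione, isobutene may be lost thermally before ring closure, or the electron-rich ynol ether may oligomerise at 110 °C. The fallback sets out from 11 and comes back at 14. The ynol ether of 11 would be semihydrogenated (H2, Pd/CaCO3 poisoned with Pb(OAc)2, quinoline, EtOAc, rt) to the enol ether 3-tert-butoxy-2-heneicosyl-4-hydroxy-4-[(Z)-2-methoxyethenyl]cyclobut-2-en-1-one F1. Heating F1 in toluene (80–110 °C) should give, by 4π ring opening, 6π-electrocyclisation of the resulting dienylketene and tautomerisation, the hydroquinone 2-tert-butoxy-3-heneicosyl-5-methoxybenzene-1,4-diol F2. Oxidation with Ag2O and K2CO3 in Et2O would return to 14. This is still a four-to-six ring expansion with the same connectivity, but it is pericyclic and has no five-ring channel.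

Step 3. Diethylamine or lithium methoxide may attack the vinylogous ester of 7 in competition with the acetylide, and the ynol ether carbinol may undergo acid-triggered Meyer–Schuster-type rearrangement or hydration during work-up. The fallback sets out from 7 and comes back at 14, and it avoids any ynol ether. Ethynylmagnesium bromide (HC≡CMgBr, THF, −78 °C) would add to the same carbonyl of 7 to give 3-tert-butoxy-4-ethynyl-2-heneicosyl-4-hydroxycyclobut-2-en-1-one F3. Moore rearrangement of F3 (p-xylene, 138 °C) would give 2-tert-butoxy-3-heneicosyl-1,4-benzoquinone F4. Conjugate addition of methanol (MeOH, ZnCl2, rt) with reoxidation by air or Ag2O would then place the methoxy group at C5 and return to 14. C5 is the expected site because the C2 alkoxy group deactivates the C4 carbonyl, so the C1 enone directs the nucleophile to its β-carbon (the 2,5-pattern known for alkoxyquinones).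

Step 2. The waxy iodide may precipitate or undergo Wurtz-type coupling during the lithium–iodine exchange, and the tert-butyl vinylogous ester may lose isobutene under the trifluoroacetic anhydride-triggered transposition. The fallback sets out from 2 and comes back at 7, with the tert-butyl group installed last. Compound 2 would be converted (Mg, THF, reflux) into heneicosylmagnesium iodide F5. F5 would be added to commercial diisopropyl squarate (THF, −78 °C; aq NH4Cl) to give 4-heneicosyl-4-hydroxy-2,3-diisopropoxycyclobut-2-en-1-one F6. Catalytic concentrated HCl in CH2Cl2 would rearrange F6 to 3-heneicosyl-4-isopropoxycyclobut-3-ene-1,2-dione F7. Hydrolysis (6 M HCl, dioxane, reflux) would give the semisquaric acid 3-heneicosyl-4-hydroxycyclobut-3-ene-1,2-dione F8. O-tert-butylation of this vinylogous acid with tert-butyl 2,2,2-trichloroacetimidate (CH2Cl2/cyclohexane, rt) would give 7; alkylation at either oxygen of the symmetric vinylogous carboxylate gives the same compound.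

**Further compounds**

F1 | step 4 | 3-tert-butoxy-2-heneicosyl-4-hydroxy-4-[(Z)-2-methoxyethenyl]cyclobut-2-en-1-one | CCCCCCCCCCCCCCCCCCCCCC1=C(OC(C)(C)C)C(O)(/C=C\OC)C1=O
F2 | step 4 | 2-tert-butoxy-3-heneicosyl-5-methoxybenzene-1,4-diol | CCCCCCCCCCCCCCCCCCCCCc1c(OC(C)(C)C)c(O)cc(OC)c1O
F3 | step 3 | 3-tert-butoxy-4-ethynyl-2-heneicosyl-4-hydroxycyclobut-2-en-1-one | CCCCCCCCCCCCCCCCCCCCCC1=C(OC(C)(C)C)C(O)(C#C)C1=O
F4 | step 3 | 2-tert-butoxy-3-heneicosyl-1,4-benzoquinone | CCCCCCCCCCCCCCCCCCCCCC1=C(OC(C)(C)C)C(=O)C=CC1=O
F5 | step 2 | heneicosylmagnesium iodide | CCCCCCCCCCCCCCCCCCCCC[Mg]I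
F6 | step 2 | 4-heneicosyl-4-hydroxy-2,3-diisopropoxycyclobut-2-en-1-one | CCCCCCCCCCCCCCCCCCCCCC1(O)C(=O)C(OC(C)C)=C1OC(C)C
F7 | step 2 | 3-heneicosyl-4-isopropoxycyclobut-3-ene-1,2-dione | CCCCCCCCCCCCCCCCCCCCCC1=C(OC(C)C)C(=O)C1=O
F8 | step 2 | 3-heneicosyl-4-hydroxycyclobut-3-ene-1,2-dione | CCCCCCCCCCCCCCCCCCCCCC1=C(O)C(=O)C1=O
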